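**Plan**

Numbering: ring A has C1 (CO2H), C2 (OMe), C3 (CH(OAc)CH2CHMe2) and C6 (OAr); ring B has C1' (ether O), C2' (OH), C4' (Me) and C6' (enone).
Enabling feature: C2–OMe, C1–CO2H and C6–OAr sit on three adjacent carbons of ring A, so the C1–C6 edge can be read as the triple bond of an aryne polarised by the neighbouring C2 methoxy group.
Cuts: the PMB group on C2'–O, the C6'–vinyl bond (Heck), then C6–O and C1–CO2H in one operation (aryne, ring B phenoxide, CO2), then C1–Si (directed metalation) and the carbinol C–CH2 bond (Grignard).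
Forward: no ring is built and both arenes are bought. Ring A becomes the silylaryl triflate (steps 1–8), ring B the bromophenol (steps 9–11), step 12 joins them with CO2, and steps 13–14 add the enone and free the phenol.
Stereochemistry: the only stereocentre (S) is set by asymmetric transfer hydrogenation of the aryl isobutyl ketone in step 4 and is not touched afterwards. The E alkene follows from the Heck mechanism.

Key step: step 12

Remark: the SMILES descriptor translates to S at the carbinol carbon (O > aryl > CH2 > H). This priority order holds in every intermediate, so the descriptor never changes.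

**Ring A**

Step 1
Reactants: 1 4-hydroxy-2-methoxybenzaldehyde
Product: 2 4-formyl-3-methoxyphenyl N,N-diethylcarbamate
Conditions: Et2NCOCl, K2CO3, MeCN, reflux
Reagents that add atoms: N,N-diethylcarbamoyl chloride, CCN(CC)C(=O)Cl
Why: O-carbamoylation of the phenoxide is routine and installs the strongest oxygen-based directing group for the later metalation, while also masking the acidic phenol for the Grignard step.

Step 2
Reactants: 2 4-formyl-3-methoxyphenyl N,N-diethylcarbamate; 3 isobutylmagnesium bromide
Product: 4 rac-4-(1-hydroxy-3-methylbutyl)-3-methoxyphenyl N,N-diethylcarbamate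
Conditions: i-BuMgBr, THF, −78 to 0 °C; aq. NH4Cl
Reagents that add atoms: isobutylmagnesium bromide 3, CC(C)C[Mg]Br
Why: Grignard addition to the aldehyde is much faster than attack on the tertiary carbamate at low temperature, and the racemic centre formed here is erased in step 3.

Step 3
Reactants: 4 rac-4-(1-hydroxy-3-methylbutyl)-3-methoxyphenyl N,N-diethylcarbamate
Product: 5 3-methoxy-4-(3-methylbutanoyl)phenyl N,N-diethylcarbamate
Conditions: Dess–Martin periodinane, CH2Cl2, rt
Reagents that add atoms: none
Why: Dess–Martin oxidation turns the secondary benzylic alcohol into the ketone under near-neutral conditions that leave carbamate and methyl ether untouched.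

Step 4
Reactants: 5 3-methoxy-4-(3-methylbutanoyl)phenyl N,N-diethylcarbamate
Product: 6 4-[(1S)-1-hydroxy-3-methylbutyl]-3-methoxyphenyl N,N-diethylcarbamate
Conditions: RuCl(p-cymene)[(S,S)-TsDPEN] (1 mol %), HCO2H/Et3N 5:2, 30 °C
Reagents that add atoms: none
Why: In Noyori–Ikariya asymmetric transfer hydrogenation the CH/π contact between the substrate aryl group and the p-cymene ligand of the (S,S) catalyst should direct hydride to the Re face of the aryl alkyl ketone and give the S carbinol.

Step 5
Reactants: 6 4-[(1S)-1-hydroxy-3-methylbutyl]-3-methoxyphenyl N,N-diethylcarbamate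
Product: 8 4-[(1S)-1-hydroxy-3-methylbutyl]-3-methoxy-2-(trimethylsilyl)phenyl N,N-diethylcarbamate, via bis-silylated carbamate 7 (not isolated)
Conditions: s-BuLi (2.3 equiv), TMEDA, THF, −78 °C; TMSCl, −78 °C to rt; K2CO3 (cat.), MeOH, rt
Reagents that add atoms: chlorotrimethylsilane, C[Si](C)(C)Cl
Why: In this directed ortho metalation the first equivalent of base forms the lithium alkoxide (which also shields the benzylic C–H and hence the stereocentre), the second removes the C1 proton flanked by carbamate and methoxy groups, TMSCl silylates carbon and oxygen, and methanolysis frees the alcohol again.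

Step 6
Reactants: 8 4-[(1S)-1-hydroxy-3-methylbutyl]-3-methoxy-2-(trimethylsilyl)phenyl N,N-diethylcarbamate
Product: 9 4-[(1S)-1-hydroxy-3-methylbutyl]-3-methoxy-2-(trimethylsilyl)phenol
Conditions: LiAlH4, THF, 0 °C to rt; aq. potassium sodium tartrate
Reagents that add atoms: none
Why: Hydride reduction of the aryl carbamate expels the phenoxide without hydrolytic base, so the C1–Si bond survives, and a temperature at or below rt with a non-acidic work-up should prevent quinone methide formation at the carbinol.

Step 7
Reactants: 9 4-[(1S)-1-hydroxy-3-methylbutyl]-3-methoxy-2-(trimethylsilyl)phenol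
Product: 10 4-[(1S)-1-hydroxy-3-methylbutyl]-3-methoxy-2-(trimethylsilyl)phenyl trifluoromethanesulfonate
Conditions: PhNTf2, i-Pr2NEt, MeCN, rt
Reagents that add atoms: N-phenylbis(trifluoromethanesulfonimide), O=S(=O)(N(c1ccccc1)S(=O)(=O)C(F)(F)F)C(F)(F)F
Why: Chemoselective O-triflation works because N-phenyltriflimide sulfonylates phenoxides but not neutral secondary alcohols, and the triflate also removes the para-oxygen push that could ionise the benzylic position.

Step 8
Reactants: 10 4-[(1S)-1-hydroxy-3-methylbutyl]-3-methoxy-2-(trimethylsilyl)phenyl trifluoromethanesulfonate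
Product: 11 (1S)-1-[2-methoxy-4-(trifluoromethylsulfonyloxy)-3-(trimethylsilyl)phenyl]-3-methylbutyl acetate
Conditions: Ac2O, pyridine, DMAP (cat.), CH2Cl2, 0 °C to rt
Reagents that add atoms: acetic anhydride, CC(=O)OC(C)=O
Why: DMAP-catalysed acetylation takes place at oxygen with retention at carbon, and amine bases do not trigger loss of the silyl and triflate groups.

**Ring B**

Step 9
Reactants: 12 2-hydroxy-4-methylbenzaldehyde
Product: 13 2-(4-methoxybenzyloxy)-4-methylbenzaldehyde
Conditions: PMBCl, K2CO3, DMF, 60 °C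
Reagents that add atoms: 4-methoxybenzyl chloride, COc1ccc(CCl)cc1
Why: Williamson etherification of the salicylaldehyde phenoxide places the PMB group on the oxygen meta to the methyl group, which is the future C2'–O.

Step 10
Reactants: 13 2-(4-methoxybenzyloxy)-4-methylbenzaldehyde
Product: 15 2-(4-methoxybenzyloxy)-4-methylphenol, via aryl formate 14 (not isolated)
Conditions: mCPBA, CH2Cl2, rt; aq. NaHCO3 wash; K2CO3, MeOH, rt
Reagents that add atoms: 3-chloroperoxybenzoic acid, O=C(OO)c1cccc(Cl)c1
Why: In this Baeyer–Villiger (Dakin-type) oxidation the electron-rich ortho-alkoxyaryl group migrates in preference to hydride, and methanolysis of the formate gives a catechol whose two oxygens are differentiated without any selectivity question.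

Step 11
Reactants: 15 2-(4-methoxybenzyloxy)-4-methylphenol
Product: 16 2-bromo-6-(4-methoxybenzyloxy)-4-methylphenol
Conditions: NBS, i-Pr2NH (cat.), CH2Cl2, 0 °C, dark
Reagents that add atoms: N-bromosuccinimide, O=C1CCC(=O)N1Br
Why: In amine-mediated ortho bromination of a phenol whose para position is blocked by methyl, the hydrogen-bonded N-bromoamine should deliver bromine next to the free OH, which activates far more strongly than either aryl ether.

**Union and completion**

Step 12
Reactants: 11 (1S)-1-[2-methoxy-4-(trifluoromethylsulfonyloxy)-3-(trimethylsilyl)phenyl]-3-methylbutyl acetate; 16 2-bromo-6-(4-methoxybenzyloxy)-4-methylphenol; 17 carbon dioxide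
Product: 22 3-[(1S)-1-acetoxy-3-methylbutyl]-6-[2-bromo-6-(4-methoxybenzyloxy)-4-methylphenoxy]-2-methoxybenzoic acid, via potassium phenoxide 18 (not isolated), via aryne 19 (not isolated), via C1 aryl anion 20 (not isolated), via potassium carboxylate 21 (not isolated)
Conditions: 16 (1.5 equiv), KH, THF, 0 °C; 18-crown-6, KF, dry CO2 (1 atm), slow addition of 11, 0 °C to rt; cold 1 M HCl
Reagents that add atoms: carbon dioxide 17, O=C=O
Why: Proposed new method: in this three-component aryne difunctionalisation fluoride strips the trimethylsilyl group from C1 and the C6 triflate departs, so aryne 19 is released slowly in a proton-free medium; phenoxide 18 bonds to C6, the C1 carbanion 20 thus formed adds to dissolved CO2, and acidification of carboxylate 21 gives 22. The closest known reaction types are the three-component coupling of arynes with secondary amines and CO2 to anthranilic acids under KF/18-crown-6 in THF, and the fluoride-mediated O-arylation of hindered phenols by silylaryl triflates; what is untested is an anionic oxygen nucleophile in the CO2-terminated version. The selectivity required is attack at C6 and not at C1, and the C2 methoxy group supplies it: its inductive pull distorts the aryne so that C6 is the more linear and electrophilic terminus, it stabilises charge building up at C1, and it screens C1 sterically. No ring closes and no stereocentre is created, and the S carbinol carbon on C3 takes no part in any bond change. Carboxylation should win over protonation because 18 is made with KH (only H2 is released), THF replaces acidic nitrile solvents and a CO2 atmosphere is maintained, while reversible carbonate formation from 18 and CO2 merely lowers the free phenoxide concentration. Ring B is brought in as the C6' bromide because a carbonyl or enone at that position would act as an internal electrophile towards 20.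

Step 13
Reactants: 22 3-[(1S)-1-acetoxy-3-methylbutyl]-6-[2-bromo-6-(4-methoxybenzyloxy)-4-methylphenoxy]-2-methoxybenzoic acid; 23 methyl vinyl ketone
Product: 24 3-[(1S)-1-acetoxy-3-methylbutyl]-2-methoxy-6-{2-(4-methoxybenzyloxy)-4-methyl-6-[(1E)-3-oxobut-1-enyl]phenoxy}benzoic acid
Conditions: 23, Pd2(dba)3, [HP(t-Bu)3]BF4, Cy2NMe, dioxane, 50 °C
Reagents that add atoms: methyl vinyl ketone 23, C=CC(C)=O
Why: In this Mizoroki–Heck reaction the bulky electron-rich phosphine allows oxidative addition of the hindered bromide at mild temperature, syn insertion at the terminal carbon of 23 followed by syn β-hydride elimination gives the E enone, and phosphine-ligated palladium at 50 °C should not decarboxylate the benzoate.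

Step 14
Reactants: 24 3-[(1S)-1-acetoxy-3-methylbutyl]-2-methoxy-6-{2-(4-methoxybenzyloxy)-4-methyl-6-[(1E)-3-oxobut-1-enyl]phenoxy}benzoic acid
Product: 25 3-[(1S)-1-acetoxy-3-methylbutyl]-6-{2-hydroxy-4-methyl-6-[(1E)-3-oxobut-1-enyl]phenoxy}-2-methoxybenzoic acid (CNP0281268.1)
Conditions: DDQ, CH2Cl2/pH 7 buffer, 0 °C to rt
Reagents that add atoms: none
Why: Oxidative cleavage of the 4-methoxybenzyl ether by DDQ (hydride abstraction, then hydrolysis of the oxocarbenium ion) runs at neutral pH and should spare the acid-labile benzylic acetate, the enone and the carboxylic acid.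

**Compound list**

1 | 4-hydroxy-2-methoxybenzaldehyde | COc1cc(O)ccc1C=O | starting material
2 | 4-formyl-3-methoxyphenyl N,N-diethylcarbamate | COc1cc(OC(=O)N(CC)CC)ccc1C=O | intermediate
3 | isobutylmagnesium bromide | CC(C)C[Mg]Br | starting material
4 | rac-4-(1-hydroxy-3-methylbutyl)-3-methoxyphenyl N,N-diethylcarbamate | COc1cc(OC(=O)N(CC)CC)ccc1C(O)CC(C)C | intermediate
5 | 3-methoxy-4-(3-methylbutanoyl)phenyl N,N-diethylcarbamate | COc1cc(OC(=O)N(CC)CC)ccc1C(=O)CC(C)C | intermediate
6 | 4-[(1S)-1-hydroxy-3-methylbutyl]-3-methoxyphenyl N,N-diethylcarbamate | COc1cc(OC(=O)N(CC)CC)ccc1[C@H](CC(C)C)O | intermediate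
7 | 3-methoxy-4-[(1S)-3-methyl-1-(trimethylsilyloxy)butyl]-2-(trimethylsilyl)phenyl N,N-diethylcarbamate | COc1c([C@H](CC(C)C)O[Si](C)(C)C)ccc(OC(=O)N(CC)CC)c1[Si](C)(C)C | intermediate
8 | 4-[(1S)-1-hydroxy-3-methylbutyl]-3-methoxy-2-(trimethylsilyl)phenyl N,N-diethylcarbamate | COc1c([C@H](CC(C)C)O)ccc(OC(=O)N(CC)CC)c1[Si](C)(C)C | intermediate
9 | 4-[(1S)-1-hydroxy-3-methylbutyl]-3-methoxy-2-(trimethylsilyl)phenol | COc1c([C@H](CC(C)C)O)ccc(O)c1[Si](C)(C)C | intermediate
10 | 4-[(1S)-1-hydroxy-3-methylbutyl]-3-methoxy-2-(trimethylsilyl)phenyl trifluoromethanesulfonate | COc1c([C@H](CC(C)C)O)ccc(OS(=O)(=O)C(F)(F)F)c1[Si](C)(C)C | intermediate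
11 | (1S)-1-[2-methoxy-4-(trifluoromethylsulfonyloxy)-3-(trimethylsilyl)phenyl]-3-methylbutyl acetate | COc1c([C@H](CC(C)C)OC(C)=O)ccc(OS(=O)(=O)C(F)(F)F)c1[Si](C)(C)C | intermediate
12 | 2-hydroxy-4-methylbenzaldehyde | Cc1ccc(C=O)c(O)c1 | starting material
13 | 2-(4-methoxybenzyloxy)-4-methylbenzaldehyde | COc1ccc(COc2cc(C)ccc2C=O)cc1 | intermediate
14 | 2-(4-methoxybenzyloxy)-4-methylphenyl formate | COc1ccc(COc2cc(C)ccc2OC=O)cc1 | intermediate
15 | 2-(4-methoxybenzyloxy)-4-methylphenol | COc1ccc(COc2cc(C)ccc2O)cc1 | intermediate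
16 | 2-bromo-6-(4-methoxybenzyloxy)-4-methylphenol | Cc1cc(Br)c(O)c(OCc2ccc(OC)cc2)c1 | intermediate
17 | carbon dioxide | O=C=O | starting material
18 | potassium 2-bromo-6-(4-methoxybenzyloxy)-4-methylphenoxide | Cc1cc(Br)c([O-])c(OCc2ccc(OC)cc2)c1.[K+] | intermediate
19 | (1S)-1-(3,4-didehydro-2-methoxyphenyl)-3-methylbutyl acetate (C1–C6 aryne of ring A) | COC1=C([C@H](CC(C)C)OC(C)=O)C=CC#C1 | intermediate
20 | potassium C1 aryl anion of the ring A/ring B diaryl ether | COc1c([C@H](CC(C)C)OC(C)=O)ccc(Oc2c(OCc3ccc(OC)cc3)cc(C)cc2Br)[c-]1.[K+] | intermediate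
21 | potassium salt of acid 22 | COc1c([C@H](CC(C)C)OC(C)=O)ccc(Oc2c(OCc3ccc(OC)cc3)cc(C)cc2Br)c1C(=O)[O-].[K+] | intermediate
22 | 3-[(1S)-1-acetoxy-3-methylbutyl]-6-[2-bromo-6-(4-methoxybenzyloxy)-4-methylphenoxy]-2-methoxybenzoic acid | COc1c([C@H](CC(C)C)OC(C)=O)ccc(Oc2c(OCc3ccc(OC)cc3)cc(C)cc2Br)c1C(=O)O | intermediate
23 | methyl vinyl ketone (but-3-en-2-one) | C=CC(C)=O | starting material
24 | 3-[(1S)-1-acetoxy-3-methylbutyl]-2-methoxy-6-{2-(4-methoxybenzyloxy)-4-methyl-6-[(1E)-3-oxobut-1-enyl]phenoxy}benzoic acid | COc1c([C@H](CC(C)C)OC(C)=O)ccc(Oc2c(OCc3ccc(OC)cc3)cc(C)cc2/C=C/C(C)=O)c1C(=O)O | intermediate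
25 | 3-[(1S)-1-acetoxy-3-methylbutyl]-6-{2-hydroxy-4-methyl-6-[(1E)-3-oxobut-1-enyl]phenoxy}-2-methoxybenzoic acid (CNP0281268.1) | COc1c([C@H](CC(C)C)OC(C)=O)ccc(Oc2c(O)cc(C)cc2/C=C/C(C)=O)c1C(=O)O | target

**Step count**

Total step count: 14.
Longest linear sequence: 11 steps (steps 1–8 and 12–14).

**Steps most likely to fail**

Step 12. Several processes could intervene:
- The C1 anion may be protonated, by the acetate methyl group or by traces of water, before it meets CO2.
- The phenoxide may be held back as its carbonate.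
- The triflyl group may be transferred from 11 to the phenoxide.
- Carboxylate 21 may be arylated by a second aryne.

The fallback is a carboxylate-assisted Ullmann ether synthesis and uses known chemistry throughout. It sets out from Grignard reagent 3 and phenol 16 and comes back at 22. Commercial 4-bromo-2-methoxybenzaldehyde F1 is taken through the operations of steps 2–4. These give racemic 1-(4-bromo-2-methoxyphenyl)-3-methylbutan-1-ol F2, then 1-(4-bromo-2-methoxyphenyl)-3-methylbutan-1-one F3, then (1S)-1-(4-bromo-2-methoxyphenyl)-3-methylbutan-1-ol F4. LiN(i-Pr)2 (two equivalents, THF, −78 °C) removes the ring proton between Br and OMe, and a CO2 quench gives 6-bromo-3-[(1S)-1-hydroxy-3-methylbutyl]-2-methoxybenzoic acid F5. Ac2O/pyridine gives 3-[(1S)-1-acetoxy-3-methylbutyl]-6-bromo-2-methoxybenzoic acid F6. Cu2O and K2CO3 in DMF/pyridine at about 100 °C then couple F6 with 16 to give 22. The ortho carboxylate activates its own C–Br bond in preference to that of ring B.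

Step 5. Metalation of the lithium alkoxide may stall or drift to C5. It may also be followed by carbamoyl migration (anionic Fries rearrangement) before silylation at the crowded C1.

The fallback silylates before the carbinol exists. It sets out from 2 and comes back at 8. Ethylene glycol (TsOH, toluene, water removal) converts 2 into 4-(1,3-dioxolan-2-yl)-3-methoxyphenyl N,N-diethylcarbamate F7, which carries no acidic proton. s-BuLi/TMEDA and then TMSCl give 4-(1,3-dioxolan-2-yl)-3-methoxy-2-(trimethylsilyl)phenyl N,N-diethylcarbamate F8. PPTS in wet acetone releases 4-formyl-3-methoxy-2-(trimethylsilyl)phenyl N,N-diethylcarbamate F9. The operations of steps 2–4 then lead through racemic 4-(1-hydroxy-3-methylbutyl)-3-methoxy-2-(trimethylsilyl)phenyl N,N-diethylcarbamate F10 and 3-methoxy-4-(3-methylbutanoyl)-2-(trimethylsilyl)phenyl N,N-diethylcarbamate F11 to 8.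

Step 13. Migratory insertion may be slow at the crowded arylpalladium centre, and 23 may polymerise on prolonged heating. The 2,6-dioxygenated benzoate may also lose CO2 at divalent palladium.

The fallback separates aryl–vinyl bond formation from enone formation. It sets out from 22 and comes back at 24. Base-free Stille vinylation with tributyl(vinyl)stannane (Pd(PPh3)4, toluene, 90 °C) gives 3-[(1S)-1-acetoxy-3-methylbutyl]-6-[2-ethenyl-6-(4-methoxybenzyloxy)-4-methylphenoxy]-2-methoxybenzoic acid F12. Olefin cross-metathesis of F12 with 23 (second-generation Hoveyda–Grubbs catalyst, CH2Cl2, 40 °C) should give the E enone 24.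

**Further compounds**

F1 | step 12 | 4-bromo-2-methoxybenzaldehyde | COc1cc(Br)ccc1C=O
F2 | step 12 | rac-1-(4-bromo-2-methoxyphenyl)-3-methylbutan-1-ol | COc1cc(Br)ccc1C(O)CC(C)C
F3 | step 12 | 1-(4-bromo-2-methoxyphenyl)-3-methylbutan-1-one | COc1cc(Br)ccc1C(=O)CC(C)C
F4 | step 12 | (1S)-1-(4-bromo-2-methoxyphenyl)-3-methylbutan-1-ol | COc1cc(Br)ccc1[C@H](CC(C)C)O
F5 | step 12 | 6-bromo-3-[(1S)-1-hydroxy-3-methylbutyl]-2-methoxybenzoic acid | COc1c([C@H](CC(C)C)O)ccc(Br)c1C(=O)O
F6 | step 12 | 3-[(1S)-1-acetoxy-3-methylbutyl]-6-bromo-2-methoxybenzoic acid | COc1c([C@H](CC(C)C)OC(C)=O)ccc(Br)c1C(=O)O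
F7 | step 5 | 4-(1,3-dioxolan-2-yl)-3-methoxyphenyl N,N-diethylcarbamate | COc1cc(OC(=O)N(CC)CC)ccc1C1OCCO1
F8 | step 5 | 4-(1,3-dioxolan-2-yl)-3-methoxy-2-(trimethylsilyl)phenyl N,N-diethylcarbamate | COc1c(C2OCCO2)ccc(OC(=O)N(CC)CC)c1[Si](C)(C)C
F9 | step 5 | 4-formyl-3-methoxy-2-(trimethylsilyl)phenyl N,N-diethylcarbamate | COc1c(C=O)ccc(OC(=O)N(CC)CC)c1[Si](C)(C)C
F10 | step 5 | rac-4-(1-hydroxy-3-methylbutyl)-3-methoxy-2-(trimethylsilyl)phenyl N,N-diethylcarbamate | COc1c(C(O)CC(C)C)ccc(OC(=O)N(CC)CC)c1[Si](C)(C)C
F11 | step 5 | 3-methoxy-4-(3-methylbutanoyl)-2-(trimethylsilyl)phenyl N,N-diethylcarbamate | COc1c(C(=O)CC(C)C)ccc(OC(=O)N(CC)CC)c1[Si](C)(C)C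
F12 | step 13 | 3-[(1S)-1-acetoxy-3-methylbutyl]-6-[2-ethenyl-6-(4-methoxybenzyloxy)-4-methylphenoxy]-2-methoxybenzoic acid | COc1c([C@H](CC(C)C)OC(C)=O)ccc(Oc2c(OCc3ccc(OC)cc3)cc(C)cc2C=C)c1C(=O)O
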